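## Retrosynthetic overview

1. The target comes from a silyl-protected tricyclic ester by late C11 acetylation, C6 oxidation with olefin shift, and angeloylation of the neopentyl alcohol; its C2–H comes from radical deoxygenation of a tertiary aldol oxalate.
2. The seven-membered ring is closed by an intramolecular ester-enolate aldol (C1–C2 bond) onto the carbonyl of a bicyclo[3.1.1]heptan-6-one; C1 is relayed from the bought C11 silyloxy centre.
3. The cyclobutane and the six-membered ring are formed together by an intramolecular vinylketene–alkene [2+2] cycloaddition of an acyclic (2E,6E)-dienoic acid; the face is set by a bought C6 silyloxy centre (A(1,3) strain), C8 by the olefin geometry.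
4. The acyclic acid comes from a one-pot double Negishi coupling of a gem-dibromoalkene (C2–C8, from (R)-3-hydroxy-γ-butyrolactone) with an alkylzinc (C9–C11 and C1, from (R)-3-silyloxyglutaric acid methyl half-ester) and Me2Zn.
5. Ring order: four- and six-membered rings in one step, then the seven-membered ring.

Atom labels used below: C1 = quaternary carbon carrying CH3 and CH2O; C2, C3, C7, C8 = cyclobutane carbons (C2 bonded to C1, C8 carrying CH3, C3 and C7 the bridgeheads); C4(CH3)=C5–C6(=O) = three-carbon bridge from C3 to C7; C9–C10–C11(O) = chain from C8 to C1. TBS = tert-butyldimethylsilyl, TES = triethylsilyl.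

Assumption: both chiral starting materials are bought as single enantiomers.

## Route

Step 1
Reactants: 1 (3R)-5-methoxy-5-oxo-3-(TBSO)pentanoic acid
Product: 2 methyl (3R)-5-hydroxy-3-(TBSO)pentanoate
Conditions: BH3·SMe2, THF, 0 → 23 °C; MeOH quench
Reagents that add atoms: none
Why: Borane reduces the free carboxylic acid chemoselectively (acyloxyborane pathway) while the methyl ester and silyl ether are inert and the bought C11 stereocentre is untouched.

Step 2
Reactants: 2 methyl (3R)-5-hydroxy-3-(TBSO)pentanoate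
Product: 3 methyl (3S)-5-iodo-3-(TBSO)pentanoate
Conditions: I2, PPh3, imidazole, CH2Cl2, 0 → 23 °C
Reagents that add atoms: iodine [I][I]
Why: Appel-type iodination converts the primary alcohol into the iodide by SN2 at CH2 under neutral conditions that spare the β-silyloxy ester.

Step 3
Reactants: 3 methyl (3S)-5-iodo-3-(TBSO)pentanoate
Product: 5 methyl (2RS,3R)-5-iodo-2-methyl-3-(TBSO)pentanoate, via lithium enolate 4 (not isolated)
Conditions: LiN(i-Pr)2, THF, −78 °C; then MeI, −78 → −40 °C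
Reagents that add atoms: iodomethane IC
Why: Kinetic ester-enolate alkylation installs the future C1 methyl group; the new α-centre is left as an epimer mixture on purpose because it is planarised again in the aldol of step 12.

Step 4
Reactants: 6 (4R)-4-hydroxyoxolan-2-one [(R)-3-hydroxy-γ-butyrolactone]
Product: 7 (4R)-4-(TESO)oxolan-2-one
Conditions: Et3SiCl, imidazole, CH2Cl2, 0 → 23 °C
Reagents that add atoms: chlorotriethylsilane CC[Si](Cl)(CC)CC
Why: Imidazole-promoted O-silylation masks the bought secondary alcohol (future C6 oxygen) as the bulky ether that later steers the cycloaddition.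

Step 5
Reactants: 7 (4R)-4-(TESO)oxolan-2-one
Product: 8 (4R)-5-hydroxy-4-(TESO)pentan-2-one (equilibrating with its cyclic hemiketal)
Conditions: MeLi (1.05 equiv), THF, −78 °C; AcOH quench at −78 °C
Reagents that add atoms: methyllithium [Li]C
Why: Nucleophilic mono-addition of MeLi to the lactone stops at the lithium hemiketal at −78 °C and so delivers the methyl ketone (C4 plus its methyl) after the cold quench without disturbing C6.

Step 6
Reactants: 8 (4R)-5-hydroxy-4-(TESO)pentan-2-one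
Product: 9 (2R)-4-oxo-2-(TESO)pentanal
Conditions: Dess–Martin periodinane, pyridine, CH2Cl2, 0 → 23 °C; used crude
Reagents that add atoms: none
Why: Dess–Martin oxidation of the primary alcohol (open-chain tautomer of the hemiketal) gives the α-silyloxy aldehyde under buffered, non-epimerising conditions.

Step 7
Reactants: 9 (2R)-4-oxo-2-(TESO)pentanal
Product: 10 (4R)-6,6-dibromo-4-(TESO)hex-5-en-2-one
Conditions: CBr4, PPh3, 2,6-lutidine, CH2Cl2, 0 °C
Reagents that add atoms: tetrabromomethane BrC(Br)(Br)Br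
Why: Ramirez dibromo-olefination (first half of the Corey–Fuchs sequence) is selective for the aldehyde over the methyl ketone and introduces C8 as a gem-dibromoalkene.

Step 8
Reactants: 10 (4R)-6,6-dibromo-4-(TESO)hex-5-en-2-one
Product: 11 tert-butyl (2E,5R)-7,7-dibromo-3-methyl-5-(TESO)hepta-2,6-dienoate
Conditions: (EtO)2P(O)CH2CO2t-Bu, NaH, THF, 0 → 23 °C; (2E) isomer separated
Reagents that add atoms: tert-butyl (diethoxyphosphoryl)acetate CCOP(=O)(CC(=O)OC(C)(C)C)OCC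
Why: Horner–Wadsworth–Emmons olefination of the methyl ketone adds C2–C3 as the β-methyl enoate with the ester trans to the chain, which later directs γ-deprotonation to the methyl group.

Step 9
Reactants: 5 methyl (2RS,3R)-5-iodo-2-methyl-3-(TBSO)pentanoate; 11 tert-butyl (2E,5R)-7,7-dibromo-3-methyl-5-(TESO)hepta-2,6-dienoate
Product: 14 diester 1-tert-butyl 12-methyl (2E,5R,6E,10R,11RS)-3,7,11-trimethyl-10-(TBSO)-5-(TESO)dodeca-2,6-dienedioate, via alkylzinc iodide 12 (not isolated), via bromoalkene 13 (not isolated)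
Conditions: 5, Zn, LiCl, THF, 40 °C; then 11, PdCl2(DPEphos) (5 mol %), 0 → 23 °C; then Me2Zn, Pd(P(t-Bu)3)2 (5 mol %), 23 °C
Reagents that add atoms: dimethylzinc C[Zn]C
Why: Tandem Negishi cross-coupling of the 1,1-dibromoalkene replaces the less hindered bromine (trans to the C6 substituent) by the alkylzinc and then the remaining cis bromine by methyl with retention, so the (6E) trisubstituted olefin is formed as a single isomer.

Step 10
Reactants: 14 diester 1-tert-butyl 12-methyl (2E,5R,6E,10R,11RS)-3,7,11-trimethyl-10-(TBSO)-5-(TESO)dodeca-2,6-dienedioate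
Product: 16 (2E,5R,6E,10R,11RS)-12-methoxy-3,7,11-trimethyl-12-oxo-10-(TBSO)-5-(TESO)dodeca-2,6-dienoic acid, via triethylsilyl ester 15 (not isolated)
Conditions: Et3SiOTf, 2,6-lutidine, CH2Cl2, 0 °C; then H2O/THF
Reagents that add atoms: none
Why: Silyl triflate-promoted cleavage of the tert-butyl ester (loss of isobutene, hydrolysis of the silyl ester on work-up) frees the acid without touching the methyl ester or the silyl ethers.

Step 11
Reactants: 16 (2E,5R,6E,10R,11RS)-12-methoxy-3,7,11-trimethyl-12-oxo-10-(TBSO)-5-(TESO)dodeca-2,6-dienoic acid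
Product: 19 methyl (2RS,3R)-2-methyl-5-[(1S,4R,5S,7S)-7-methyl-2-methylidene-6-oxo-4-(TESO)bicyclo[3.1.1]heptan-7-yl]-3-(TBSO)pentanoate, via acid chloride 17 (not isolated), via vinylketene 18 (not isolated)
Conditions: 1-chloro-N,N,2-trimethylprop-1-en-1-amine, CH2Cl2, 0 → 23 °C; then syringe-pump addition to Et3N, toluene, 110 °C (0.005 M)
Reagents that add atoms: none
Why: γ-Deprotonation of the acid chloride gives a vinylketene whose intramolecular [2+2] cycloaddition to the trisubstituted olefin (ketene carbonyl carbon to the less substituted C7) builds the cyclobutanone and the six-membered ring at once; the (E) olefin geometry puts the C8 methyl syn to the new bridge and A(1,3) strain (C6–H in the olefin plane next to the cis C8 methyl, OTES turned away) selects the olefin face, so the bought C6 centre sets C3, C7 and C8.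

Step 12
Reactants: 19 methyl (2RS,3R)-2-methyl-5-[(1S,4R,5S,7S)-7-methyl-2-methylidene-6-oxo-4-(TESO)bicyclo[3.1.1]heptan-7-yl]-3-(TBSO)pentanoate
Product: 22 methyl (1S,2S,3S,4R,7S,8S,11R)-2-[(2-methoxy-2-oxoacetyl)oxy]-3,7-dimethyl-9-methylidene-4-(TBSO)-11-(TESO)tricyclo[5.4.0.0^2,8]undecane-3-carboxylate, via lithium enolate 20 (not isolated), via lithium aldolate 21 (not isolated)
Conditions: LiN(i-Pr)2, THF, −78 °C, 1 h; then ClC(O)CO2Me, −78 → −40 °C
Reagents that add atoms: methyl chlorooxoacetate COC(=O)C(=O)Cl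
Why: Intramolecular ester-enolate aldol addition to the strained, non-enolisable cyclobutanone closes the seven-membered ring on the only face the tether can reach, the enolate reacting through the conformer with C11–H eclipsing the enolate double bond (A(1,3) strain) so that the C1 methyl ends cis to the C11 silyloxy group, and the hindered tertiary aldolate is trapped in situ as its methyl oxalate.

Step 13
Reactants: 22 methyl (1S,2S,3S,4R,7S,8S,11R)-2-[(2-methoxy-2-oxoacetyl)oxy]-3,7-dimethyl-9-methylidene-4-(TBSO)-11-(TESO)tricyclo[5.4.0.0^2,8]undecane-3-carboxylate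
Product: 23 methyl (1S,2R,3R,4R,7S,8S,11R)-3,7-dimethyl-9-methylidene-4-(TBSO)-11-(TESO)tricyclo[5.4.0.0^2,8]undecane-3-carboxylate
Conditions: Bu3SnH, AIBN (cat.), toluene, 110 °C
Reagents that add atoms: none
Why: Barton-type (Dolan–MacMillan) radical deoxygenation of the tertiary oxalate gives the C2 cyclobutyl radical, which is held by the seven-membered ring and takes hydrogen from Bu3SnH on its only open face to set C2–H.

Step 14
Reactants: 23 methyl (1S,2R,3R,4R,7S,8S,11R)-3,7-dimethyl-9-methylidene-4-(TBSO)-11-(TESO)tricyclo[5.4.0.0^2,8]undecane-3-carboxylate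
Product: 24 [(1S,2R,3S,4R,7S,8S,11R)-3,7-dimethyl-9-methylidene-4-(TBSO)-11-(TESO)tricyclo[5.4.0.0^2,8]undecan-3-yl]methanol
Conditions: LiAlH4, Et2O, 0 → 23 °C
Reagents that add atoms: none
Why: LiAlH4 reduces the neopentyl methyl ester to the primary alcohol without affecting the silyl ethers or the isolated olefin.

Step 15
Reactants: 24 [(1S,2R,3S,4R,7S,8S,11R)-3,7-dimethyl-9-methylidene-4-(TBSO)-11-(TESO)tricyclo[5.4.0.0^2,8]undecan-3-yl]methanol
Product: 25 [(1S,2R,3S,4R,7S,8S,11R)-3,7-dimethyl-9-methylidene-4-(TBSO)-11-(TESO)tricyclo[5.4.0.0^2,8]undecan-3-yl]methyl (2Z)-2-methylbut-2-enoate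
Conditions: (2Z)-2-methylbut-2-enoic acid, 2,4,6-Cl3C6H2COCl, Et3N, toluene, 23 °C; then 24, 75 °C
Reagents that add atoms: angelic acid C/C=C(/C)C(=O)O
Why: Yamaguchi mixed-anhydride esterification run without DMAP acylates the neopentyl alcohol with the angeloyl group while avoiding isomerisation to the tiglate.

Step 16
Reactants: 25 [(1S,2R,3S,4R,7S,8S,11R)-3,7-dimethyl-9-methylidene-4-(TBSO)-11-(TESO)tricyclo[5.4.0.0^2,8]undecan-3-yl]methyl (2Z)-2-methylbut-2-enoate
Product: 26 [(1S,2R,3S,4R,7S,8S,11R)-11-hydroxy-3,7-dimethyl-9-methylidene-4-(TBSO)tricyclo[5.4.0.0^2,8]undecan-3-yl]methyl (2Z)-2-methylbut-2-enoate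
Conditions: PPTS (cat.), MeOH/CH2Cl2, 0 °C
Reagents that add atoms: none
Why: Mild acid-catalysed methanolysis removes the triethylsilyl ether selectively because the tert-butyldimethylsilyl ether of the hindered C11 alcohol is far slower to solvolyse.

Step 17
Reactants: 26 [(1S,2R,3S,4R,7S,8S,11R)-11-hydroxy-3,7-dimethyl-9-methylidene-4-(TBSO)tricyclo[5.4.0.0^2,8]undecan-3-yl]methyl (2Z)-2-methylbut-2-enoate
Product: 28 [(1S,2R,3S,4R,7S,8S)-3,7,9-trimethyl-11-oxo-4-(TBSO)tricyclo[5.4.0.0^2,8]undec-9-en-3-yl]methyl (2Z)-2-methylbut-2-enoate, via exo-methylene ketone 27 (not isolated)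
Conditions: Dess–Martin periodinane, pyridine, CH2Cl2, 0 → 23 °C; then DBU (0.2 equiv), 23 °C
Reagents that add atoms: none
Why: Dess–Martin oxidation of the C6 alcohol gives the β,γ-unsaturated ketone and a base-mediated 1,3-prototropic shift then moves the exocyclic olefin into conjugation, which also removes the C6 control centre once it has served.

Step 18
Reactants: 28 [(1S,2R,3S,4R,7S,8S)-3,7,9-trimethyl-11-oxo-4-(TBSO)tricyclo[5.4.0.0^2,8]undec-9-en-3-yl]methyl (2Z)-2-methylbut-2-enoate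
Product: 29 [(1S,2R,3S,4R,7S,8S)-4-hydroxy-3,7,9-trimethyl-11-oxotricyclo[5.4.0.0^2,8]undec-9-en-3-yl]methyl (2Z)-2-methylbut-2-enoate
Conditions: HF·pyridine, THF, 0 → 23 °C
Reagents that add atoms: none
Why: Fluoride-induced desilylation with HF·pyridine frees the C11 alcohol under non-basic conditions that leave the angelate geometry and the enone intact.

Step 19
Reactants: 29 [(1S,2R,3S,4R,7S,8S)-4-hydroxy-3,7,9-trimethyl-11-oxotricyclo[5.4.0.0^2,8]undec-9-en-3-yl]methyl (2Z)-2-methylbut-2-enoate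
Product: 30 [(1S,2R,3S,4R,7S,8S)-4-acetoxy-3,7,9-trimethyl-11-oxotricyclo[5.4.0.0^2,8]undec-9-en-3-yl]methyl (2Z)-2-methylbut-2-enoate (target)
Conditions: Ac2O, pyridine, DMAP (cat.), CH2Cl2, 23 °C
Reagents that add atoms: acetic anhydride CC(=O)OC(C)=O
Why: DMAP-catalysed O-acetylation of the secondary alcohol proceeds with retention at C11 and completes the target.

## Compound list

1 | (3R)-5-methoxy-5-oxo-3-(TBSO)pentanoic acid [(R)-3-(tert-butyldimethylsilyloxy)glutaric acid monomethyl ester] | OC(=O)C[C@H](CC(=O)OC)O[Si](C)(C)C(C)(C)C | starting material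
2 | methyl (3R)-5-hydroxy-3-(TBSO)pentanoate | OCC[C@H](CC(=O)OC)O[Si](C)(C)C(C)(C)C | intermediate
3 | methyl (3S)-5-iodo-3-(TBSO)pentanoate | ICC[C@H](CC(=O)OC)O[Si](C)(C)C(C)(C)C | intermediate
4 | lithium enolate of 3 | ICC[C@H](C=C(OC)O[Li])O[Si](C)(C)C(C)(C)C | intermediate
5 | methyl (2RS,3R)-5-iodo-2-methyl-3-(TBSO)pentanoate | ICC[C@H](C(C)C(=O)OC)O[Si](C)(C)C(C)(C)C | intermediate
6 | (4R)-4-hydroxyoxolan-2-one [(R)-3-hydroxy-γ-butyrolactone] | O=C1C[C@@H](O)CO1 | starting material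
7 | (4R)-4-(TESO)oxolan-2-one | O=C1C[C@@H](O[Si](CC)(CC)CC)CO1 | intermediate
8 | (4R)-5-hydroxy-4-(TESO)pentan-2-one (with its cyclic hemiketal) | CC(=O)C[C@@H](O[Si](CC)(CC)CC)CO | intermediate
9 | (2R)-4-oxo-2-(TESO)pentanal | CC(=O)C[C@@H](O[Si](CC)(CC)CC)C=O | intermediate
10 | (4R)-6,6-dibromo-4-(TESO)hex-5-en-2-one | CC(=O)C[C@@H](O[Si](CC)(CC)CC)C=C(Br)Br | intermediate
11 | tert-butyl (2E,5R)-7,7-dibromo-3-methyl-5-(TESO)hepta-2,6-dienoate | CC(C)(C)OC(=O)/C=C(C)/C[C@@H](O[Si](CC)(CC)CC)C=C(Br)Br | intermediate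
12 | [(3R,4RS)-5-methoxy-4-methyl-5-oxo-3-(TBSO)pentyl]zinc iodide | I[Zn]CC[C@H](C(C)C(=O)OC)O[Si](C)(C)C(C)(C)C | intermediate
13 | 1-tert-butyl 12-methyl (2E,5R,6Z,10R,11RS)-7-bromo-3,11-dimethyl-10-(TBSO)-5-(TESO)dodeca-2,6-dienedioate | CC(C)(C)OC(=O)/C=C(C)/C[C@@H](O[Si](CC)(CC)CC)/C=C(Br)/CC[C@@H](O[Si](C)(C)C(C)(C)C)C(C)C(=O)OC | intermediate
14 | 1-tert-butyl 12-methyl (2E,5R,6E,10R,11RS)-3,7,11-trimethyl-10-(TBSO)-5-(TESO)dodeca-2,6-dienedioate | CC(C)(C)OC(=O)/C=C(C)/C[C@@H](O[Si](CC)(CC)CC)/C=C(C)/CC[C@@H](O[Si](C)(C)C(C)(C)C)C(C)C(=O)OC | intermediate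
15 | 12-methyl 1-triethylsilyl (2E,5R,6E,10R,11RS)-3,7,11-trimethyl-10-(TBSO)-5-(TESO)dodeca-2,6-dienedioate | CC[Si](CC)(CC)OC(=O)/C=C(C)/C[C@@H](O[Si](CC)(CC)CC)/C=C(C)/CC[C@@H](O[Si](C)(C)C(C)(C)C)C(C)C(=O)OC | intermediate
16 | (2E,5R,6E,10R,11RS)-12-methoxy-3,7,11-trimethyl-12-oxo-10-(TBSO)-5-(TESO)dodeca-2,6-dienoic acid | OC(=O)/C=C(C)/C[C@@H](O[Si](CC)(CC)CC)/C=C(C)/CC[C@@H](O[Si](C)(C)C(C)(C)C)C(C)C(=O)OC | intermediate
17 | methyl (2RS,3R,6E,8R,10E)-12-chloro-2,6,10-trimethyl-12-oxo-3-(TBSO)-8-(TESO)dodeca-6,10-dienoate | ClC(=O)/C=C(C)/C[C@@H](O[Si](CC)(CC)CC)/C=C(C)/CC[C@@H](O[Si](C)(C)C(C)(C)C)C(C)C(=O)OC | intermediate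
18 | methyl (2RS,3R,6E,8R)-2,6-dimethyl-10-methylidene-12-oxo-3-(TBSO)-8-(TESO)dodeca-6,11-dienoate (vinylketene) | O=C=CC(=C)C[C@@H](O[Si](CC)(CC)CC)/C=C(C)/CC[C@@H](O[Si](C)(C)C(C)(C)C)C(C)C(=O)OC | intermediate
19 | methyl (2RS,3R)-2-methyl-5-[(1S,4R,5S,7S)-7-methyl-2-methylidene-6-oxo-4-(TESO)bicyclo[3.1.1]heptan-7-yl]-3-(TBSO)pentanoate | COC(=O)C(C)[C@H](O[Si](C)(C)C(C)(C)C)CC[C@]1(C)[C@@H]2C(=O)[C@H]1C(=C)C[C@H]2O[Si](CC)(CC)CC | intermediate
20 | lithium enolate of 19 (ester enolate at C1) | COC(O[Li])=C(C)[C@H](O[Si](C)(C)C(C)(C)C)CC[C@]1(C)[C@@H]2C(=O)[C@H]1C(=C)C[C@H]2O[Si](CC)(CC)CC | intermediate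
21 | lithium alkoxide of methyl (1S,2S,3S,4R,7S,8S,11R)-2-hydroxy-3,7-dimethyl-9-methylidene-4-(TBSO)-11-(TESO)tricyclo[5.4.0.0^2,8]undecane-3-carboxylate | COC(=O)[C@]1(C)[C@]2(O[Li])[C@H]3C(=C)C[C@@H](O[Si](CC)(CC)CC)[C@@H]2[C@@]3(C)CC[C@H]1O[Si](C)(C)C(C)(C)C | intermediate
22 | methyl (1S,2S,3S,4R,7S,8S,11R)-2-[(2-methoxy-2-oxoacetyl)oxy]-3,7-dimethyl-9-methylidene-4-(TBSO)-11-(TESO)tricyclo[5.4.0.0^2,8]undecane-3-carboxylate | COC(=O)[C@]1(C)[C@]2(OC(=O)C(=O)OC)[C@H]3C(=C)C[C@@H](O[Si](CC)(CC)CC)[C@@H]2[C@@]3(C)CC[C@H]1O[Si](C)(C)C(C)(C)C | intermediate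
23 | methyl (1S,2R,3R,4R,7S,8S,11R)-3,7-dimethyl-9-methylidene-4-(TBSO)-11-(TESO)tricyclo[5.4.0.0^2,8]undecane-3-carboxylate | COC(=O)[C@]1(C)[C@@H]2[C@H]3C(=C)C[C@@H](O[Si](CC)(CC)CC)[C@@H]2[C@@]3(C)CC[C@H]1O[Si](C)(C)C(C)(C)C | intermediate
24 | [(1S,2R,3S,4R,7S,8S,11R)-3,7-dimethyl-9-methylidene-4-(TBSO)-11-(TESO)tricyclo[5.4.0.0^2,8]undecan-3-yl]methanol | OC[C@]1(C)[C@@H]2[C@H]3C(=C)C[C@@H](O[Si](CC)(CC)CC)[C@@H]2[C@@]3(C)CC[C@H]1O[Si](C)(C)C(C)(C)C | intermediate
25 | [(1S,2R,3S,4R,7S,8S,11R)-3,7-dimethyl-9-methylidene-4-(TBSO)-11-(TESO)tricyclo[5.4.0.0^2,8]undecan-3-yl]methyl (2Z)-2-methylbut-2-enoate | C/C=C(/C)C(=O)OC[C@]1(C)[C@@H]2[C@H]3C(=C)C[C@@H](O[Si](CC)(CC)CC)[C@@H]2[C@@]3(C)CC[C@H]1O[Si](C)(C)C(C)(C)C | intermediate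
26 | [(1S,2R,3S,4R,7S,8S,11R)-11-hydroxy-3,7-dimethyl-9-methylidene-4-(TBSO)tricyclo[5.4.0.0^2,8]undecan-3-yl]methyl (2Z)-2-methylbut-2-enoate | C/C=C(/C)C(=O)OC[C@]1(C)[C@@H]2[C@H]3C(=C)C[C@@H](O)[C@@H]2[C@@]3(C)CC[C@H]1O[Si](C)(C)C(C)(C)C | intermediate
27 | [(1S,2R,3S,4R,7S,8S)-3,7-dimethyl-9-methylidene-11-oxo-4-(TBSO)tricyclo[5.4.0.0^2,8]undecan-3-yl]methyl (2Z)-2-methylbut-2-enoate | C/C=C(/C)C(=O)OC[C@]1(C)[C@@H]2[C@H]3C(=C)CC(=O)[C@@H]2[C@@]3(C)CC[C@H]1O[Si](C)(C)C(C)(C)C | intermediate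
28 | [(1S,2R,3S,4R,7S,8S)-3,7,9-trimethyl-11-oxo-4-(TBSO)tricyclo[5.4.0.0^2,8]undec-9-en-3-yl]methyl (2Z)-2-methylbut-2-enoate | C/C=C(/C)C(=O)OC[C@]1(C)[C@@H]2[C@H]3C(C)=CC(=O)[C@@H]2[C@@]3(C)CC[C@H]1O[Si](C)(C)C(C)(C)C | intermediate
29 | [(1S,2R,3S,4R,7S,8S)-4-hydroxy-3,7,9-trimethyl-11-oxotricyclo[5.4.0.0^2,8]undec-9-en-3-yl]methyl (2Z)-2-methylbut-2-enoate | C/C=C(/C)C(=O)OC[C@]1(C)[C@@H]2[C@H]3C(C)=CC(=O)[C@@H]2[C@@]3(C)CC[C@H]1O | intermediate
30 | [(1S,2R,3S,4R,7S,8S)-4-acetoxy-3,7,9-trimethyl-11-oxotricyclo[5.4.0.0^2,8]undec-9-en-3-yl]methyl (2Z)-2-methylbut-2-enoate | C/C=C(/C)C(=O)OC[C@]1(C)[C@@H]2[C@H]3C(C)=CC(=O)[C@@H]2[C@@]3(C)CC[C@H]1OC(C)=O | target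

## Step count and risks

Total step count: 19. Longest linear sequence: 16 steps (from 6, steps 4–19); the three steps from 1 to 5 run in parallel.

The three steps most likely to fail:

Step 11 (vinylketene [2+2]). The risks are competing γ-deprotonation at C5, ketene oligomerisation and incomplete facial control. The fallback sets out from 16 and comes back at 19. Acid 16 is coupled with pyrrolidine (pivaloyl chloride, Et3N; then pyrrolidine) to the pyrrolidine amide F1. Tf2O and 2,6-di-tert-butyl-4-methylpyridine in ClCH2CH2Cl convert it into the vinylketeniminium triflate F2, which is much more electrophilic than the ketene and should undergo the same intramolecular [2+2] at 25–60 °C under the same A(1,3) control, giving the cyclobutaniminium triflate F3. Aqueous NaHCO3 hydrolyses F3 to 19.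

Step 12 (aldol and in-situ oxalylation). The risks are retro-aldol and failure to acylate the very hindered tertiary aldolate; the C1 selectivity rests on a conformational model. The fallback sets out from 19 and comes back at 24. The aldol is run as in step 12 but quenched with AcOH at −78 °C, and the β-hydroxy ester F4 is isolated. LiAlH4 reduces it to the 1,3-diol F5. 1,1'-Thiocarbonyldiimidazole and DMAP in toluene at 80 °C close the six-membered cyclic thionocarbonate F6, so the tertiary oxygen is derivatised intramolecularly. Bu3SnH with Et3B/air at 23 °C cleaves the tertiary C–O bond (more stable radical) to the S-stannyl thiocarbonate F7, and K2CO3/MeOH releases 24.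

Step 13 (radical deoxygenation at 110 °C). The risk is β-scission of the strained cyclobutyl radical before hydrogen transfer. The fallback sets out from 19 and comes back at 24. The aldolate of step 12 is trapped with ClP(O)(OEt)2 instead, giving the tertiary diethyl phosphate F8. Li in EtNH2/t-BuOH/THF at −78 → 0 °C (dissolving-metal deoxygenation, radical anion to carbanion, protonated on the open face) removes the phosphate. The same conditions reduce the methyl ester, so 24 is obtained directly.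

## Further compounds

F1 | step 11 | methyl (2RS,3R,6E,8R,10E)-2,6,10-trimethyl-12-oxo-12-(pyrrolidin-1-yl)-3-(TBSO)-8-(TESO)dodeca-6,10-dienoate | O=C(/C=C(C)/C[C@@H](O[Si](CC)(CC)CC)/C=C(C)/CC[C@@H](O[Si](C)(C)C(C)(C)C)C(C)C(=O)OC)N1CCCC1
F2 | step 11 | vinylketeniminium triflate from F1 (N-pyrrolidinium C=C=N+ in place of the amide, 3-methylidene) | C=C(C[C@@H](O[Si](CC)(CC)CC)/C=C(C)/CC[C@@H](O[Si](C)(C)C(C)(C)C)C(C)C(=O)OC)C=C=[N+]1CCCC1.[O-]S(=O)(=O)C(F)(F)F
F3 | step 11 | cyclobutaniminium triflate corresponding to ketone 19 (pyrrolidin-1-ium-1-ylidene at the cyclobutanone carbon, ring configuration as in 19) | COC(=O)C(C)[C@H](O[Si](C)(C)C(C)(C)C)CC[C@]1(C)[C@@H]2C(=[N+]3CCCC3)[C@H]1C(=C)C[C@H]2O[Si](CC)(CC)CC.[O-]S(=O)(=O)C(F)(F)F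
F4 | step 12 | methyl (1S,2S,3S,4R,7S,8S,11R)-2-hydroxy-3,7-dimethyl-9-methylidene-4-(TBSO)-11-(TESO)tricyclo[5.4.0.0^2,8]undecane-3-carboxylate | COC(=O)[C@]1(C)[C@]2(O)[C@H]3C(=C)C[C@@H](O[Si](CC)(CC)CC)[C@@H]2[C@@]3(C)CC[C@H]1O[Si](C)(C)C(C)(C)C
F5 | step 12 | (1S,2S,3S,4R,7S,8S,11R)-3-(hydroxymethyl)-3,7-dimethyl-9-methylidene-4-(TBSO)-11-(TESO)tricyclo[5.4.0.0^2,8]undecan-2-ol | OC[C@]1(C)[C@]2(O)[C@H]3C(=C)C[C@@H](O[Si](CC)(CC)CC)[C@@H]2[C@@]3(C)CC[C@H]1O[Si](C)(C)C(C)(C)C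
F6 | step 12 | cyclic thionocarbonate (1,3-dioxane-2-thione) joining the C2 oxygen and the C1 CH2O of F5 | S=C4OC[C@]1(C)[C@]2(O4)[C@H]3C(=C)C[C@@H](O[Si](CC)(CC)CC)[C@@H]2[C@@]3(C)CC[C@H]1O[Si](C)(C)C(C)(C)C
F7 | step 12 | O-{[(1S,2R,3S,4R,7S,8S,11R)-3,7-dimethyl-9-methylidene-4-(TBSO)-11-(TESO)tricyclo[5.4.0.0^2,8]undecan-3-yl]methyl} S-(tributylstannyl) carbonothioate | CCCC[Sn](CCCC)(CCCC)SC(=O)OC[C@]1(C)[C@@H]2[C@H]3C(=C)C[C@@H](O[Si](CC)(CC)CC)[C@@H]2[C@@]3(C)CC[C@H]1O[Si](C)(C)C(C)(C)C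
F8 | step 13 | methyl (1S,2S,3S,4R,7S,8S,11R)-2-[(diethoxyphosphoryl)oxy]-3,7-dimethyl-9-methylidene-4-(TBSO)-11-(TESO)tricyclo[5.4.0.0^2,8]undecane-3-carboxylate | COC(=O)[C@]1(C)[C@]2(OP(=O)(OCC)OCC)[C@H]3C(=C)C[C@@H](O[Si](CC)(CC)CC)[C@@H]2[C@@]3(C)CC[C@H]1O[Si](C)(C)C(C)(C)C
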